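## Retrosynthetic overview

1. 8 ⇒ 7: the only ring (the butenolide) closes last, by lactonisation of a (Z)-γ-hydroxy enoate in the flask of the key step.
2. 7 ⇒ 6 + 5: the C4–C5 bond comes from alkenylchromium 6, a β-acylvinyl anion (sp2 homoenolate) equivalent, and phenylacetaldehyde 5. Two carbonyl-derived, normally electrophilic carbons are joined, and C5 (S) is set by a chiral chromium ligand.
3. 6 ⇒ 4: (Z)-enol triflate of a β-keto ester, whose ketone carbon becomes the nucleophile.
4. 4 ⇒ 3 ⇒ 1 + 2: O-triflation, then C-benzylation of ethyl 3-oxo-4-phenylbutanoate.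

Assumption: ethyl 3-oxo-4-phenylbutanoate is bought as a catalogue chemical, and the chromium ligand is used as the enantiomer that gives Re-face addition; this sense must be confirmed on the first run (sign of rotation, chiral HPLC), and both hands of the ligand are equally available.

## Route

Step 1
Reactants: 1 ethyl 3-oxo-4-phenylbutanoate (1.15 equiv); 2 benzyl bromide (1.0 equiv)
Product: 3 ethyl 2-benzyl-3-oxo-4-phenylbutanoate (racemic at C2)
Conditions: K2CO3 (1.2 equiv), acetone, reflux
Reagents that add atoms: none
Why: Only the doubly activated C2–H is deprotonated by K2CO3, so SN2 C-benzylation (acetoacetic ester alkylation) gives the mono-benzyl keto ester, a slight excess of 1 suppresses dialkylation, and the racemic C2 centre is erased in step 2.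

Step 2
Reactants: 3 ethyl 2-benzyl-3-oxo-4-phenylbutanoate
Product: 4 ethyl (2Z)-2-benzyl-4-phenyl-3-(trifluoromethanesulfonyloxy)but-2-enoate
Conditions: Tf2O (1.5 equiv), saturated aq LiOH, toluene, 5–10 °C
Reagents that add atoms: triflic anhydride, O=S(=O)(OS(=O)(=O)C(F)(F)F)C(F)(F)F
Why: The β-keto ester gives its lithium-chelated (Z)-enolate (C2–H is far more acidic than the benzylic C4–H), and O-triflation of that chelate places OTf cis to the ester (Frantz-type stereoselective enol triflation).

Step 3
Reactants: 4 ethyl (2Z)-2-benzyl-4-phenyl-3-(trifluoromethanesulfonyloxy)but-2-enoate (1.3 equiv); 5 phenylacetaldehyde (1.0 equiv, freshly distilled)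
Product: 8 (S)-maculalactone A, via alkenylchromium 6 (not isolated), via hydroxy ester 7 (not isolated)
Conditions: CrCl2 (10 mol %), the appropriate enantiomer of a Kishi-type oxazoline sulfonamide ligand (11 mol %), proton sponge (11 mol %), NiCl2·(2,9-dimethyl-1,10-phenanthroline) (2 mol %), Mn powder (2 equiv), Cp2ZrCl2 (1.2 equiv), LiCl (2 equiv), MeCN, rt; aq citric acid work-up
Reagents that add atoms: none
Why: Proposed new method: zerovalent nickel inserts into the C–OTf bond of 4 and transmetalation to trivalent chromium gives 6, in which the former ketone carbon is a β-acylvinyl anion (sp2 homoenolate) equivalent that adds to the aldehyde carbon of 5 on its Re face inside the chiral sulfonamide–chromium complex, setting C5 as S; the alkoxide of 7, held cis to the ester, then expels ethoxide to close the butenolide under non-basic conditions that leave the acidic C5–H untouched; the closest known reaction types are Nozaki–Hiyama–Kishi couplings of (Z)-β-iodo- and β-triflyloxy-acrylates with aldehydes to give butenolides and Kishi's catalytic asymmetric chromium–sulfonamide alkenylation of aldehydes, which I do not know to have been shown for a tetrasubstituted, ester-bearing alkenyl partner.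

## Compound list

1 | ethyl 3-oxo-4-phenylbutanoate | CCOC(=O)CC(=O)Cc1ccccc1 | starting material
2 | benzyl bromide | BrCc1ccccc1 | starting material
3 | ethyl 2-benzyl-3-oxo-4-phenylbutanoate (racemic) | CCOC(=O)C(Cc1ccccc1)C(=O)Cc1ccccc1 | intermediate
4 | ethyl (2Z)-2-benzyl-4-phenyl-3-(trifluoromethanesulfonyloxy)but-2-enoate | CCOC(=O)/C(Cc1ccccc1)=C(\OS(=O)(=O)C(F)(F)F)Cc1ccccc1 | intermediate
5 | phenylacetaldehyde | O=CCc1ccccc1 | starting material
6 | (Z)-alkenylchromium formed in the flask (trivalent chromium, chiral ligand not drawn, shown as the dichloride) | CCOC(=O)/C(Cc1ccccc1)=C(\[Cr](Cl)Cl)Cc1ccccc1 | intermediate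
7 | ethyl (2Z,4S)-2,3-dibenzyl-4-hydroxy-5-phenylpent-2-enoate (formed in the flask as its metal alkoxide) | CCOC(=O)/C(Cc1ccccc1)=C(\[C@@H](O)Cc1ccccc1)Cc1ccccc1 | intermediate
8 | (S)-maculalactone A, (5S)-3,4,5-tribenzylfuran-2(5H)-one | O=C1O[C@@H](Cc2ccccc2)C(Cc2ccccc2)=C1Cc1ccccc1 | target

## Step count and risks

Total steps: 3. Longest linear sequence: 3.

Steps most likely to fail, most risky first:

Step 3. The risks are the level of enantioselectivity (the cis ester can compete with the chiral ligand for chromium), slow addition of a tetrasubstituted alkenylchromium, and homocoupling or reduction of 4. The fallback sets out from triflate 4 and comes back to the route at hydroxy ester 7. Carbonylative Stille coupling of 4 (Pd(PPh3)4, LiCl, CO 1 atm, benzyltributylstannane, THF, 55 °C) gives ethyl (2Z)-2,3-dibenzyl-4-oxo-5-phenylpent-2-enoate F1. Reduction of this ketone with (R)-Me-CBS (20 mol %) and catecholborane in toluene at −78 °C delivers hydride to the Re face (alkenyl as the large group, benzyl as the small one) and gives the (S)-alcohol 7, which closes to 8 on mild acid. The stereocentre is then set by reagent-controlled reduction and no longer in the C–C bond-forming step.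

Step 2. The risks are incomplete Z selectivity for a tetrasubstituted enol triflate and base-induced loss of triflic acid to an allenoate. The fallback sets out from benzyl bromide 2 and comes back to the route at alkenylchromium 6. Coupling of 2 with 3-phenylprop-1-yne (PdCl2(MeCN)2, XPhos, Cs2CO3, MeCN, 65 °C) gives 1,4-diphenylbut-2-yne F2. Ti(OiPr)4 and 2 equiv iPrMgCl (Et2O, −50 °C) convert it into the alkyne–titanium complex F3, and CO2 inserts to give the oxatitanacyclopentenone F4. Iodine cleaves the remaining Ti–C bond with retention to give (2Z)-2-benzyl-3-iodo-4-phenylbut-2-enoic acid F5, whose geometry is fixed by the metallacycle. EtI and K2CO3 in DMF give ethyl (2Z)-2-benzyl-3-iodo-4-phenylbut-2-enoate F6, which takes the place of 4 in step 3 and gives the same alkenylchromium 6.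

Step 1. The risks are dialkylation and some O-alkylation. The fallback sets out from keto ester 1 and comes back to the route at 3. Knoevenagel condensation of 1 with benzaldehyde (piperidine, AcOH, toluene, Dean–Stark) gives ethyl 2-benzylidene-3-oxo-4-phenylbutanoate F7 as an E/Z mixture. Conjugate reduction with Hantzsch ester (EtOH, 60 °C) gives 3; a second benzyl group cannot be introduced this way.

## Further compounds

F1 | step 3 | ethyl (2Z)-2,3-dibenzyl-4-oxo-5-phenylpent-2-enoate | CCOC(=O)/C(Cc1ccccc1)=C(\C(=O)Cc1ccccc1)Cc1ccccc1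
F2 | step 2 | 1,4-diphenylbut-2-yne | C(C#CCc1ccccc1)c1ccccc1
F3 | step 2 | alkyne–titanium complex, 2,3-dibenzyl-1,1-diisopropoxytitanacyclopropene | CC(C)O[Ti]1(OC(C)C)C(Cc2ccccc2)=C1Cc1ccccc1
F4 | step 2 | 3,4-dibenzyl-2,2-diisopropoxy-1-oxa-2-titanacyclopent-3-en-5-one | CC(C)O[Ti]1(OC(C)C)OC(=O)C(Cc2ccccc2)=C1Cc1ccccc1
F5 | step 2 | (2Z)-2-benzyl-3-iodo-4-phenylbut-2-enoic acid | OC(=O)/C(Cc1ccccc1)=C(\I)Cc1ccccc1
F6 | step 2 | ethyl (2Z)-2-benzyl-3-iodo-4-phenylbut-2-enoate | CCOC(=O)/C(Cc1ccccc1)=C(\I)Cc1ccccc1
F7 | step 1 | ethyl 2-benzylidene-3-oxo-4-phenylbutanoate (E/Z mixture) | CCOC(=O)C(=Cc1ccccc1)C(=O)Cc1ccccc1
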